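**Retrosynthetic overview**
1. The target comes from a hexa-O-benzyl 4β-aryl-flavan-3-one by α-face hydride reduction of C3=O, desilylation and debenzylation. In the ketone, the C4 aryl group dictates the 3,4-cis alcohol.
2. The key disconnection is C4 (ring C)–C6 (ring D). The partners are the enolonium (α-carbonyl cation) form of a flavan-3-one silyl enol ether and the C6–H of a silyl-protected mollisacacidin. Both carbons are innately nucleophilic.
3. Both partners come from one monomer, tri-O-benzylmollisacacidin, by bis-silylation or by silylative 1,2-elimination to the enol silane.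
4. The monomer derives from tri-O-benzylfustin (NaBH4), then the (αR,βS)-epoxychalcone (Juliá–Colonna), then the chalcone, then an acetophenone and a benzaldehyde.
5. Ring order: the benzene rings are bought. The pyran ring is closed once, at the monomer stage, and becomes both ring C and ring F. No ring is formed after the union.

Assumption: flavanoid numbering is used; the upper unit is rings A/B/C and the lower unit is rings D/E/F; α is the face carrying the 2-aryl group of a 2R unit and β is the opposite face; 1 and 4 are bought as such.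

**Step 1**
Reactants: 1 4'-benzyloxy-2'-hydroxyacetophenone
Product: 3 4'-benzyloxy-2'-(methoxymethoxy)acetophenone, via sodium phenoxide 2 (not isolated)
Conditions: NaH, DMF, 0 °C; then MOMCl, 0 °C → rt
Reagents that add atoms: chloromethyl methyl ether (MOMCl), COCCl
Why: Williamson O-alkylation of the fully deprotonated chelated phenol masks it, so it cannot close a flavanone in step 2 or start Algar–Flynn–Oyamada chemistry in step 3; no stereocentre is formed.

**Step 2**
Reactants: 3 4'-benzyloxy-2'-(methoxymethoxy)acetophenone; 4 3,4-bis(benzyloxy)benzaldehyde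
Product: 5 (E)-3,4,4'-tris(benzyloxy)-2'-(methoxymethoxy)chalcone
Conditions: KOH, EtOH, rt
Reagents that add atoms: none
Why: Claisen–Schmidt aldol condensation, in which E1cB loss of water gives only the conjugated E-enone and the benzyl and MOM ethers are inert to KOH.

**Step 3**
Reactants: 5 (E)-3,4,4'-tris(benzyloxy)-2'-(methoxymethoxy)chalcone
Product: 6 (αR,βS)-trans-epoxide of chalcone 5
Conditions: poly-L-leucine, urea·H2O2, DBU, THF, rt; recrystallise
Reagents that add atoms: urea–hydrogen peroxide, OO.NC(N)=O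
Why: Juliá–Colonna epoxidation (Weitz–Scheffer addition of HOO− inside the helical peptide), in which the L-polymer exposes one enone face and gives the (αR,βS)-trans-epoxide; this sets the absolute configuration of C2 and C3 of both flavan units, and any residual minor enantiomer is removed later as a separable heterochiral dimer.

**Step 4**
Reactants: 6 (αR,βS)-trans-epoxide of chalcone 5
Product: 8 (2R,3R)-7,3',4'-tri-O-benzylfustin, via 2'-hydroxy epoxychalcone 7 (not isolated)
Conditions: conc. HCl (5% v/v), MeOH–THF 1:1, 50 °C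
Reagents that add atoms: none
Why: acetal solvolysis frees the phenol, which opens the activated benzylic Cβ–O bond 6-endo with inversion while the Cα–O bond stays intact (epoxychalcone to dihydroflavonol cyclisation), so (αR,βS) maps onto the diequatorial (2R,3R)-2,3-trans product, which is also the thermodynamic isomer.

**Step 5**
Reactants: 8 (2R,3R)-7,3',4'-tri-O-benzylfustin
Product: 9 (2R,3S,4R)-7,3',4'-tri-O-benzylmollisacacidin (2,3-trans-3,4-trans flavan-3,4-diol)
Conditions: NaBH4, THF–MeOH 4:1, 0 °C
Reagents that add atoms: none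
Why: substrate-controlled borohydride reduction, in which axial hydride delivery on the β face gives the equatorial 4α-OH; this is the established outcome for 2,3-trans-dihydroflavonols.

**Step 6**
Reactants: 9 (2R,3S,4R)-7,3',4'-tri-O-benzylmollisacacidin
Product: 10 3,4-bis-O-TBS ether of 9 (configuration unchanged)
Conditions: TBSOTf (2.5 equiv), 2,6-lutidine, CH2Cl2, −78 → −20 °C
Reagents that add atoms: tert-butyldimethylsilyl triflate (TBSOTf), CC(C)(C)[Si](C)(C)OS(=O)(=O)C(F)(F)F
Why: O-silylation blocks both alcohols as bulky, weakly Lewis-basic ethers, so that ring D stays an electron-rich resorcinol-type nucleophile while the benzylic C4–O bond resists ionisation at low temperature.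

**Step 7**
Reactants: 9 (2R,3S,4R)-7,3',4'-tri-O-benzylmollisacacidin
Product: 12 (2R)-7-(benzyloxy)-2-[3,4-bis(benzyloxy)phenyl]-3-(trimethylsilyloxy)-2H-chromene, via 3,4-bis-O-TMS ether 11 (not isolated)
Conditions: TMSOTf (3.5 equiv), i-Pr2NEt (5 equiv), CH2Cl2 (0.02 M), −78 °C → rt; used crude
Reagents that add atoms: trimethylsilyl triflate (TMSOTf), C[Si](C)(C)OS(=O)(=O)C(F)(F)F
Why: Proposed new method: after exhaustive silylation, excess TMSOTf silylates the benzylic 4-oxygen, (Me3Si)2O leaves from the ortho,para-dioxygenated benzylic carbon, and the hindered amine removes the axial H-3, the only β-hydrogen (E1), which gives the flavan-3-one silyl enol ether regiospecifically, with C2 untouched and the epimerisable ketone never exposed; the closest known reaction types are the TMSOTf/i-Pr2NEt conversion of acetals into enol ethers and the pinacol-type dehydration of 1-aryl-1,2-diols to benzyl ketones.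

**Step 8 (key step)**
Reactants: 12 (2R)-7-(benzyloxy)-2-[3,4-bis(benzyloxy)phenyl]-3-(trimethylsilyloxy)-2H-chromene; 10 3,4-bis-O-TBS ether of 9
Product: 14 hexa-O-benzyl-3-oxofisetinidol-(4β→6)-mollisacacidin 3,4-bis-O-TBS ether (2,4-trans in ring C), via O-iodanyl enolate (enolonium) 13 (not isolated)
Conditions: PhI(OAc)2 (1.05 equiv), BF3·OEt2 (2.1 equiv), CH2Cl2, −78 °C; add 12; then 10 (2.5 equiv), 2,6-di-tert-butyl-4-methylpyridine, −78 → −50 °C; Et3N quench at −78 °C
Reagents that add atoms: none
Why: Proposed new method: the enol silane attacks BF3-activated trivalent iodine to give enolonium 13, whose normally nucleophilic α-carbon C4 becomes electrophilic on reductive loss of PhI and is captured by C6 of 10 (ortho to 7-OBn, para to O1, less hindered than C8), so two innately nucleophilic carbons are joined; attack is axial on the sofa-shaped ring C with the 2-aryl group equatorial, that is on the β face, and the pseudo-axial 4β-aryl ketone should also be the thermodynamic epimer because it avoids peri strain with H-5; the closest known reaction type is the two-stage α-arylation of ketone silyl enol ethers with electron-rich arenes through preformed enolonium species.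

**Step 9**
Reactants: 14 hexa-O-benzyl-3-oxofisetinidol-(4β→6)-mollisacacidin 3,4-bis-O-TBS ether
Product: 16 hexa-O-benzyl-fisetinidol-(4β→6)-mollisacacidin (free 3-OH in ring C and free 3,4-diol in ring F), via 3β-alcohol bis-TBS ether 15 (not isolated)
Conditions: NaBH4, THF–MeOH 4:1, −40 → 0 °C; then AcOH, n-Bu4NF, THF, rt → 40 °C
Reagents that add atoms: none
Why: diastereoselective ketone reduction, in which the pseudo-axial 4β-aryl group screens the β face so the small hydride adds axially from the α face and gives the equatorial 3β-OH (2,3-trans-3,4-cis); buffered fluoride then cleaves both Si–O bonds without touching a stereocentre.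

**Step 10**
Reactants: 16 hexa-O-benzyl-fisetinidol-(4β→6)-mollisacacidin
Product: 17 fisetinidol-(4β→6)-mollisacacidin (CNP0280090.2; ring C 2R,3S,4S; ring F 2R,3S,4R)
Conditions: H2 (1 atm), Pd(OH)2/C, THF–MeOH 1:1, rt, stopped at full debenzylation; Sephadex LH-20
Reagents that add atoms: none
Why: catalytic hydrogenolysis removes the six primary aryl benzyl ethers much faster than the secondary C4–OH or the ring C–O bonds react under neutral conditions (flavan-3,4-diols are themselves made by neutral catalytic hydrogenation), so no stereocentre is affected.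

**Compound list**
1 | 4'-benzyloxy-2'-hydroxyacetophenone | CC(=O)c1ccc(OCc2ccccc2)cc1O | starting material
2 | sodium phenoxide of 1 | CC(=O)c1ccc(OCc2ccccc2)cc1[O-].[Na+] | intermediate (not isolated)
3 | 4'-benzyloxy-2'-(methoxymethoxy)acetophenone | CC(=O)c1ccc(OCc2ccccc2)cc1OCOC | intermediate
4 | 3,4-bis(benzyloxy)benzaldehyde | O=Cc1ccc(OCc2ccccc2)c(OCc2ccccc2)c1 | starting material
5 | (E)-3,4,4'-tris(benzyloxy)-2'-(methoxymethoxy)chalcone | O=C(/C=C/c1ccc(OCc2ccccc2)c(OCc2ccccc2)c1)c1ccc(OCc2ccccc2)cc1OCOC | intermediate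
6 | (αR,βS)-trans-epoxide of 5 | O=C(c1ccc(OCc2ccccc2)cc1OCOC)[C@@H]1O[C@H]1c1ccc(OCc2ccccc2)c(OCc2ccccc2)c1 | intermediate
7 | (αR,βS)-2'-hydroxy epoxychalcone | O=C(c1ccc(OCc2ccccc2)cc1O)[C@@H]1O[C@H]1c1ccc(OCc2ccccc2)c(OCc2ccccc2)c1 | intermediate (not isolated)
8 | (2R,3R)-7,3',4'-tri-O-benzylfustin | c1ccccc1COc1ccc2c(c1)O[C@H](c1ccc(OCc3ccccc3)c(OCc3ccccc3)c1)[C@@H](O)C2=O | intermediate
9 | (2R,3S,4R)-7,3',4'-tri-O-benzylmollisacacidin | c1ccccc1COc1ccc2c(c1)O[C@H](c1ccc(OCc3ccccc3)c(OCc3ccccc3)c1)[C@@H](O)[C@@H]2O | intermediate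
10 | 3,4-bis-O-TBS ether of 9 (2,3-trans-3,4-trans) | c1ccccc1COc1ccc2c(c1)O[C@H](c1ccc(OCc3ccccc3)c(OCc3ccccc3)c1)[C@@H](O[Si](C)(C)C(C)(C)C)[C@@H]2O[Si](C)(C)C(C)(C)C | intermediate
11 | 3,4-bis-O-TMS ether of 9 | c1ccccc1COc1ccc2c(c1)O[C@H](c1ccc(OCc3ccccc3)c(OCc3ccccc3)c1)[C@@H](O[Si](C)(C)C)[C@@H]2O[Si](C)(C)C | intermediate (not isolated)
12 | (2R)-7-(benzyloxy)-2-[3,4-bis(benzyloxy)phenyl]-3-(trimethylsilyloxy)-2H-chromene | c1ccccc1COc1ccc2c(c1)O[C@H](c1ccc(OCc3ccccc3)c(OCc3ccccc3)c1)C(O[Si](C)(C)C)=C2 | intermediate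
13 | enolonium: (2R)-flav-3-en-3-yl O-[acetoxy(phenyl)-λ3-iodanyl] enolate (BF3-bound) | c1ccccc1COc1ccc2c(c1)O[C@H](c1ccc(OCc3ccccc3)c(OCc3ccccc3)c1)C(OI(OC(C)=O)c1ccccc1)=C2 | intermediate (not isolated)
14 | hexa-O-benzyl-3-oxofisetinidol-(4β→6)-mollisacacidin 3,4-bis-O-TBS ether | c1ccccc1COc1ccc2c(c1)O[C@H](c1ccc(OCc3ccccc3)c(OCc3ccccc3)c1)C(=O)[C@H]2c1cc2c(cc1OCc3ccccc3)O[C@H](c1ccc(OCc3ccccc3)c(OCc3ccccc3)c1)[C@@H](O[Si](C)(C)C(C)(C)C)[C@@H]2O[Si](C)(C)C(C)(C)C | intermediate
15 | hexa-O-benzyl-fisetinidol-(4β→6)-mollisacacidin 3,4-bis-O-TBS ether (3β-OH in ring C) | c1ccccc1COc1ccc2c(c1)O[C@H](c1ccc(OCc3ccccc3)c(OCc3ccccc3)c1)[C@@H](O)[C@H]2c1cc2c(cc1OCc3ccccc3)O[C@H](c1ccc(OCc3ccccc3)c(OCc3ccccc3)c1)[C@@H](O[Si](C)(C)C(C)(C)C)[C@@H]2O[Si](C)(C)C(C)(C)C | intermediate (not isolated)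
16 | hexa-O-benzyl-fisetinidol-(4β→6)-mollisacacidin | c1ccccc1COc1ccc2c(c1)O[C@H](c1ccc(OCc3ccccc3)c(OCc3ccccc3)c1)[C@@H](O)[C@H]2c1cc2c(cc1OCc3ccccc3)O[C@H](c1ccc(OCc3ccccc3)c(OCc3ccccc3)c1)[C@@H](O)[C@@H]2O | intermediate
17 | fisetinidol-(4β→6)-mollisacacidin (CNP0280090.2) | Oc1ccc2c(c1)O[C@H](c1ccc(O)c(O)c1)[C@@H](O)[C@H]2c1cc2c(cc1O)O[C@H](c1ccc(O)c(O)c1)[C@@H](O)[C@@H]2O | target

**Step count**
Total steps: 10. Longest linear sequence: 9 (steps 1–5, 7, 8, 9, 10). Step 6 is the side branch from 9.

**Steps most likely to fail**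

Risk 1, step 8. The α-keto cation may lose H-2 and aromatise to a 3-hydroxyflavylium salt. Ring A of 14 may compete with 10 as the nucleophile. The 4-OTBS group of 10 may ionise. The fallback sets out from 12 (with 10) and comes back at 14. Compound 12 is hydrolysed with aqueous citric acid in THF at 0 °C to (2R)-7,3',4'-tri-O-benzylflavan-3-one F1. Regitz diazo transfer (4-acetamidobenzenesulfonyl azide, DBU, MeCN, 0 °C) at the doubly activated C4 methylene gives (2R)-4-diazo-7,3',4'-tri-O-benzylflavan-3-one F2. F2 is then added slowly to 10 and catalytic (2,4-t-Bu2C6H3O)3PAuCl/AgSbF6 in CH2Cl2 at rt. The electrophilic α-oxo carbene of monovalent gold is again an α-carbonyl cation equivalent, but it forms under neutral, acid-free conditions and functionalises C6–H of ring D. Ketonisation of the resulting enol sets C4 under thermodynamic control and delivers 14. DBU may erode the C2 configuration, so the ee of F2 must be checked.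

Risk 2, step 7. The benzylic cation may be trapped by the enol silane already formed. The product may also isomerise to the achiral 4H-chromene enol silane. The fallback sets out from 9 and comes back at 12. Ionic hydrogenation of 9 (Et3SiH, CF3CO2H, CH2Cl2, −20 °C) removes the 4-OH and gives (2R,3S)-7,3',4'-tri-O-benzylfisetinidol F3. Dess–Martin periodinane in CH2Cl2 oxidises F3 to the flavan-3-one F1. Kinetic deprotonation at the less hindered, more acidic C4 methylene with an internal quench (LiN(SiMe3)2, TMSCl, THF, −78 °C) gives 12.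

Risk 3, step 10. The electron-rich benzylic C4–OH of ring F may be hydrogenolysed, which would give the 4-deoxy dimer. The fallback sets out from 15, isolated after the borohydride stage of step 9, and comes back at 17. Compound 15 is hydrogenolysed (H2, Pd(OH)2/C, THF–MeOH) while the bulky silyl ether still shields the C4–O bond. This gives fisetinidol-(4β→6)-mollisacacidin 3,4-bis-O-TBS ether F4. The two silyl groups are then removed from the free polyphenol with Et3N·3HF in MeCN–THF at rt, which is far too weakly acidic to ionise C4–OH, and this gives 17.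

**Further compounds**
F1 | step 8 | (2R)-7,3',4'-tri-O-benzylflavan-3-one | c1ccccc1COc1ccc2c(c1)O[C@H](c1ccc(OCc3ccccc3)c(OCc3ccccc3)c1)C(=O)C2
F2 | step 8 | (2R)-4-diazo-7,3',4'-tri-O-benzylflavan-3-one | c1ccccc1COc1ccc2c(c1)O[C@H](c1ccc(OCc3ccccc3)c(OCc3ccccc3)c1)C(=O)C2=[N+]=[N-]
F3 | step 7 | (2R,3S)-7,3',4'-tri-O-benzylfisetinidol | c1ccccc1COc1ccc2c(c1)O[C@H](c1ccc(OCc3ccccc3)c(OCc3ccccc3)c1)[C@@H](O)C2
F4 | step 10 | fisetinidol-(4β→6)-mollisacacidin 3,4-bis-O-TBS ether (free phenols) | Oc1ccc2c(c1)O[C@H](c1ccc(O)c(O)c1)[C@@H](O)[C@H]2c1cc2c(cc1O)O[C@H](c1ccc(O)c(O)c1)[C@@H](O[Si](C)(C)C(C)(C)C)[C@@H]2O[Si](C)(C)C(C)(C)C
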